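Conventions used below (ad hoc positional numbering): C1–C10 are the decalin carbons (C3 ring A carbonyl carbon, C4 gem-dimethyl carbon, C5/C10 the A/B fusion, C9 the B/C fusion CH, C8 the B/C quaternary carbon); C11 ring C CH2; C12 methyl-bearing bridgehead; C13 one-carbon bridge; C14 carboxyl-bearing bridgehead; C15 carbinol carbon; C16 ring D CH2; C17 the O–CH(CH3) carbon; C18 the γ-lactone carbonyl. β is the face of the C10 methyl, α the opposite face.

Remarks on the chemistry:
- (R)-Wieland–Miescher ketone, methyl (R)-lactate and the reagents named are taken as commercial.
- C12 of compounds 14–22 is created by protonation next to a carbonyl, cannot be controlled there and need not be, because it is planarised in dianion 28. These compounds are therefore formulated as C12-epimer pairs.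
- C14 of 22, 29, 31 and 32 is an enolisable β-keto ester carbon and is left unassigned.
- The configurations along the route were checked against the target: the (R) antipode of 1 is the one required, and C8 as created in 21 maps directly onto C8 of 39.

## Structural features

The target (39) is pentacyclic. A seven-membered α,β-unsaturated ε-lactone (ring A, C10–C1=C2–C3(=O)–O–C4Me2–C5) is fused through C5–C10 to cyclohexane ring B, which shares C8–C9 with ring C. Ring C is the six-membered ring of a bicyclo[3.2.1]octane: the one-carbon bridge C13 carries the exocyclic methylene, the two-carbon bridge C15–C16 completes cyclopentane ring D, and a γ-lactone (ring E, C14–C18(=O)–O–C17–C15) is cis-fused on C14–C15.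

There are eight stereocentres. Six form an unbroken chain C10–C9–C8–C14–C15–C17, in which C10, C8 and C14 are quaternary and C15 is a fully substituted carbinol; C5 and the quaternary C12 flank this chain. The A/B fusion is trans (H5 α), H9 is α, the C8 methyl is β-axial and 1,3-diaxial to the C10 methyl, the C15–C16 bridge lies on the α face of ring C, and the C15 hydroxyl and C17 methyl are cis on ring E.

The fragile groups are:
- the tertiary β-hydroxy carbonyl unit (C15–OH against C18, and against C13 while C13 is a ketone), which can undergo retro-aldol cleavage under base;
- the unsaturated ε-lactone with its tertiary alkyl oxygen (conjugate addition, solvolysis);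
- the 1,1-disubstituted alkene between two quaternary carbons (peracids, cationic rearrangement).

The real difficulty is the C8–C14 bond between two vicinal quaternary carbons, one of which bears an axial methyl syn to a second axial methyl, together with the adjacent bridging unit C12–C13–C14. The key step exploits exactly this: C8, its methyl carbon and C14 (the carbon that carries C18 and is attached to C13) are the three atoms of a cyclopropane. A carbene at C14, flanked by the C13 ketone and the C18 ester, can close that cyclopropane onto an exocyclic methylene at C8 of ring B.

## Logic of the disconnections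

**39 to 36.** The C1=C2 π bond is removed first. The unsaturated lactone is the most reactive group of the target, and its saturated form survives enolate and titanium chemistry. The forward step needs C2 to be the only enolisable carbon of 36, which holds because C14 is quaternary.

**36 to 35.** The C13=CH2 bond is cut to a ketone. An alkene of this kind would not survive a peracid, so it has to be made after ring A is oxidised; the ketone also provides the activation at C14 and C12 used earlier. The forward step must methylenate a non-enolisable bridging ketone without base and without touching two lactones.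

**35 to 34.** The C3–O bond of ring A is cut (oxygen removed between C3 and C4). Ring A is thus carried as a cyclohexanone, which can be protected through reductive and strongly basic steps. The forward oxidation must prefer the C3 ketone over the far more hindered C13 ketone.

**34 to 32.** The C14–C15 bond and the O–C18 bond are cut together. C13=O and C15–OH stand in an aldol relationship, and the lactone is what makes that aldol irreversible. Two rings and two stereocentres disappear, leaving a monocyclic ring C. The forward cascade needs C16 on the α face of C12 and an (R)-configured C17 that is not epimerised.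

**32 to 31 to 29.** Functional groups only: the C3 ketone and C17 hydroxyl are masked, and the C15 carbonyl is traced to a C15=CH2 group. An allylic bromide alkylates a basic enolate far better than an α-halo ketone would. The forward cleavage must spare the enolised β-keto ester.

**29 to 22 and 27.** The C12–C16 bond is cut next to the C13 ketone. This is the convergent point: the four-carbon side chain, with C17 from the chiral pool, meets the tricycle. The forward step needs γ-selectivity in a β-keto ester (hence dianion 28) and attack on the α face of C12.

**27 to 23.** The C15–C16 bond and the C15 methylene are traced to the ester carbon of a lactate, which supplies C17 with its oxygen and methyl in the correct absolute sense.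

**22 to 21.** A bond is added between C14 and the C8 methyl carbon. This converts the problem of an axial quaternary methyl next to a quaternary carbon into that of a cyclopropane. The forward cleavage must break the external cyclopropane bond and not the ring-fusion bond.

**21 to 19.** The C8–C14 bond and the CH2–C14 bond are cut together (the key step). Ring C and both adjacent quaternary carbons vanish; what remains is a decalin with an exocyclic methylene and a side chain. The forward step must add to the α face of the alkene and must prefer the π bond over C–H bonds.

**19 to 18 to 15 and 16.** The diazo group is removed and the C13–C14 bond is cut to an ester and an acetate enolate. The demand is acylation at an α-branched ester.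

**15 to 14 to 11 and 12.** The C8=CH2 bond is cut to a ketone and the C11–C12 bond to an exocyclic enone plus a propionate enolate. The C8 ketone lets C9 settle into its stable configuration by enolisation, and no epimerisable β,γ-unsaturated aldehyde is needed. The C8 ketone must be methylenated before the β-keto ester exists, otherwise the 1,5-dicarbonyl compound would close by aldol condensation.

**11 to 10 to 9 to 8.** The C9=C11 bond and the C8 oxygen are traced to the C9 ketone. This is a 1,2-carbonyl transposition by methylenation and allylic oxidation; C8 is the only allylic carbon that bears hydrogen.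

**8 to 7 to 6 to 3 to 2 to 1.** The two C4 methyl groups (one carbon from formaldehyde, one from iodomethane) and the C5 hydrogen are removed. The C9 carbonyl is parked as an alcohol so that the two ketones of 1 stay distinguishable without exchanging protecting groups.

## Other disconnections considered

**Alternative 1: enone–enol ether photocycloaddition, then ring expansion.**
- Cut: C14–C15 and C13–C16 in photoadduct A2, followed by a shift of C16 from C13 to C12.
- Forward key step: irradiation at 350 nm of enone ester A1, in which the C13=C14 enone (C12 ketone, C13 methyl) carries on C18 the ester of an (R)-configured silyl enol ether alcohol. The excited enone should bond C14 to C15 first, closing the five-membered lactone, and the diradical should then close C13–C16 to give A2. Addition of a methyl nucleophile to the C12 ketone, ionisation, migration of C16 and loss of a proton from the C13 methyl would complete ring D and the exocyclic methylene.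
- In its favour: C14, C15 and ring E arise under neutral conditions with no retro-aldol pathway, and C17 is delivered by the ester. The alkene is generated without methylenating a hindered ketone, and the ring A oxidation can precede it. On these two points the alternative is the better of the two plans.
- Against it here: A1 still contains the C8–C14 bond and the axial C8 methyl, so the hardest bond of the molecule is left to another method. The cycloaddition must choose the α face of a planar C14 next to quaternary C8. The cationic step has three bonds on C13 that could migrate and develops charge next to the acyl-bearing C14, so elimination or the wrong shift are real possibilities, and the acid needed threatens the silyl ether and the dioxolane.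
- Comparison: in structure it solves the right-hand half only, whereas the chosen plan solves the B/C junction and uses an aldol for the right-hand half. In mechanism it relies on a diradical closure and a carbocation in a strained tetracycle, against a carbenoid addition whose facial bias follows from one axial methyl. In step count it is shorter by two or three operations for rings D and E, but the preparation of A1 and of its enol ether ester gives this back, so overall it is no shorter.

**Alternative 2: aldol–lactonisation cascade as the strategic step.**
- Cut: C14–C15 and O–C18.
- Forward key step: a weak base (DBU, or K2CO3 in methanol) converts the ring C β-keto ester A3, which carries the 3-hydroxy-2-oxobutyl chain on C12, into the bridged hydroxy lactone A4. The C14 enolate adds to the C15 ketone and the C17 hydroxyl then displaces methoxide.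
- In its favour: two rings and two stereocentres under equilibrating conditions that funnel to the only epimer able to lactonise. The chosen plan uses the same transformation in step 21 (on the ring A ketone 32 rather than on a dioxolane), so on rings D and E the two plans are equal.
- Against it here: as a plan-defining step it leaves open how A3 obtains its two quaternary carbons C8 and C12 and the C8–C14 bond. The obvious answer, conjugate addition of a methyl group to a ring C enone, has to deliver the methyl syn to the C10 methyl. The cascade is reversible before lactonisation, and the α-hydroxy ketone can epimerise at C17.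
- Comparison: in structure it addresses the least difficult part of the framework. In mechanism it is a polar, thermodynamically driven closure, complementary to the kinetically controlled carbenoid addition and not in competition with it. In step count it is identical for the part it covers.

**Alternative 3: type 2 carbonyl-ene closure of ring C.**
- Cut: C11–C12.
- Forward key step: Me2AlCl activates the C11 aldehyde on C9 of A5, whose C8 carries a 3,4-dimethylcyclopent-3-enone with the C14 ester. The aldehyde carbon bonds to C12 of the tetrasubstituted alkene, a hydrogen of the C13 methyl moves to oxygen, and ring C closes to give A6 with the exocyclic methylene in place.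
- In its favour: ring C, the quaternary C12 and the alkene form in one step, the alkene never has to be made from a hindered ketone, and C12 is set by the geometry of the tether. On these points it is the equal or the better of the chosen plan.
- Against it here: A5 already contains the C8–C14 bond between two quaternary carbons, now with C14 as a stereocentre in a freely rotating substituent, so the central problem is moved to an earlier and less controlled stage. The β,γ-unsaturated ketone of A5 can slip into conjugation, and the neopentyl aldehyde is epimerisable at C9. The Lewis acid may open the dioxolane. The C11 hydroxyl of A6 must then be removed in two further steps, and C17 with its oxygen still has to be added to the hindered C15 ketone from the correct face before lactonisation.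
- Comparison: in structure it makes the bond that is easiest to make in ring C and leaves the hardest. In mechanism a concerted ene reaction is as well defined as the cyclopropanation. In step count the closure saves the methylenation, but the deoxygenation and the late two-carbon addition make the route longer overall.

Key step: step 13

## Route

Step 1
Reactants: 1 (R)-Wieland–Miescher ketone
Product: 2 9β-hydroxy enone (4aR,5R)-5-hydroxy-4a-methyl-4,4a,5,6,7,8-hexahydronaphthalen-2(3H)-one
Conditions: NaBH4 (0.3 equiv), EtOH, −10 °C
Reagents that add atoms: none
Why: Chemoselective hydride reduction: the saturated C9 ketone is more electrophilic than the vinylogous enone carbonyl and hydride enters anti to the angular methyl, giving the 9β-alcohol; this parks C9 as an alcohol through the reductive step 3.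

Step 2
Reactants: 2 9β-hydroxy enone
Product: 3 4-(phenylthiomethyl) enone (9β-hydroxy)
Conditions: PhSH, 37% aq. CH2O, Et3N, EtOH, reflux
Reagents that add atoms: formaldehyde C=O; thiophenol Sc1ccccc1
Why: Kirk–Petrow thiomethylation: hydroxymethylation of the dienolate at C4, dehydration and conjugate addition of the thiol place a CH2SPh group on the α-carbon of the enone only.

Step 3
Reactants: 3 4-(phenylthiomethyl) enone
Product: 6 trans-fused 9β-hydroxy-4,4,10-trimethyldecalin-3-one (H5 α), via lithium alkoxide of the 4-methylene ketone 4 (not isolated), via dilithium alkoxide enolate 5 (not isolated)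
Conditions: Li (5 equiv), NH3–THF, t-BuOH (1 equiv), −78 to −33 °C; MeI (excess); NH4Cl
Reagents that add atoms: iodomethane CI
Why: Dissolving-metal reductive alkylation: the first two-electron reduction protonates C5 axially, anti to the C10 methyl (trans fusion, as in reductions of octalones); the enolate expels thiophenolate (E1cB) to 4, and a second reduction gives the regiodefined C4 enolate 5, which iodomethane C-methylates to the gem-dimethyl group.

Step 4
Reactants: 6 hydroxy ketone
Product: 7 3,3-ethylenedioxy-9β-hydroxy-4,4,10-trimethyl-trans-decalin
Conditions: HOCH2CH2OH, p-TsOH (cat.), benzene, reflux (Dean–Stark)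
Reagents that add atoms: ethylene glycol OCCO
Why: Acid-catalysed ketalisation with azeotropic removal of water; only one carbonyl is present and the secondary alcohol is inert.

Step 5
Reactants: 7 hydroxy dioxolane
Product: 8 3,3-ethylenedioxy-4,4,10-trimethyl-trans-decalin-9-one
Conditions: nPr4NRuO4 (cat.), N-methylmorpholine N-oxide, 4 Å sieves, CH2Cl2, rt
Reagents that add atoms: none
Why: Ley–Griffith oxidation under neutral conditions returns the C9 ketone without touching the acid-labile dioxolane.

Step 6
Reactants: 8 C9 ketone
Product: 9 3,3-ethylenedioxy-4,4,10-trimethyl-9-methylene-trans-decalin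
Conditions: Ph3PCH3Br, KOtBu, toluene, 100 °C
Reagents that add atoms: methyltriphenylphosphonium bromide C[P+](c1ccccc1)(c1ccccc1)c1ccccc1.[Br-]
Why: Wittig methylenation of a ketone next to a quaternary carbon; the small ylide and the non-enolisable C10 side allow the forcing conditions used for camphor-type ketones.

Step 7
Reactants: 9 exocyclic alkene
Product: 10 8-hydroxy-9-methylene dioxolane (allylic alcohol; C8 epimers)
Conditions: SeO2 (cat.), t-BuOOH, CH2Cl2, 0 °C to rt
Reagents that add atoms: tert-butyl hydroperoxide CC(C)(C)OO (terminal oxidant; the oxygen is passed on by selenium dioxide O=[Se]=O)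
Why: Riley allylic oxidation in its catalytic form: ene reaction at the terminal CH2 and [2,3]-shift return the alkene to the exocyclic position; C8 is the only allylic carbon that bears hydrogen (C10 is quaternary), as in the oxidation of β-pinene to pinocarveol.

Step 8
Reactants: 10 allylic alcohol
Product: 11 3,3-ethylenedioxy-4,4,10-trimethyl-9-methylene-trans-decalin-8-one
Conditions: Dess–Martin periodinane, CH2Cl2, 0 °C
Reagents that add atoms: none
Why: Dess–Martin oxidation of the allylic alcohol; both C8 epimers converge on the α-methylene ketone, which is used at once.

Step 9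
Reactants: 11 α-methylene ketone; 12 methyl propionate
Product: 14 keto ester methyl 2-methyl-3-(3,3-ethylenedioxy-4,4,10-trimethyl-8-oxo-trans-decalin-9β-yl)propanoate (H9 α; C12 epimers), via lithium enolate of methyl propionate 13 (not isolated)
Conditions: LiN(iPr)2, THF, −78 °C; add 11, −78 to −40 °C; NH4Cl; then K2CO3 (cat.), MeOH, rt
Reagents that add atoms: none
Why: Michael addition of an ester enolate to an s-cis enone with an unhindered β-carbon (C11); the brief base treatment equilibrates C9 next to the C8 ketone to the equatorial side chain with H9 α, anti to the C10 methyl; C12 forms as both epimers, which is immaterial because it is planarised in step 18.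

Step 10
Reactants: 14 keto ester
Product: 15 methyl 2-methyl-3-(3,3-ethylenedioxy-4,4,10-trimethyl-8-methylene-trans-decalin-9β-yl)propanoate (C12 epimers)
Conditions: Ph3PCH3Br, KOtBu, THF, 0 °C to rt
Reagents that add atoms: methyltriphenylphosphonium bromide C[P+](c1ccccc1)(c1ccccc1)c1ccccc1.[Br-]
Why: Wittig methylenation of the C8 ketone, done while C13 is still an ester so that no 1,5-dicarbonyl aldol can occur; C9 already has its thermodynamically preferred configuration, so enolisation by the ylide cannot harm it.

Step 11
Reactants: 15 methylene ester; 16 methyl acetate
Product: 18 β-keto ester methyl 4-methyl-3-oxo-5-(decalin-9β-yl)pentanoate (C12 epimers), via lithium enolate of methyl acetate 17 (not isolated)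
Conditions: LiN(iPr)2 (4 equiv), 16 (4 equiv), THF, −78 °C; add 15, −78 to −20 °C; NH4Cl
Reagents that add atoms: none
Why: Crossed Claisen condensation: excess acetate enolate acylates on the methyl ester, and the product is protected as its enolate until work-up.

Step 12
Reactants: 18 β-keto ester
Product: 19 diazo β-keto ester methyl 2-diazo-4-methyl-3-oxo-5-(decalin-9β-yl)pentanoate (C12 epimers)
Conditions: 4-acetamidobenzenesulfonyl azide, Et3N, MeCN, 0 °C to rt
Reagents that add atoms: 4-acetamidobenzenesulfonyl azide CC(=O)Nc1ccc(cc1)S(=O)(=O)N=[N+]=[N-]
Why: Regitz diazo transfer to the active methylene C14; the isolated alkene and the dioxolane are inert.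

Step 13
Reactants: 19 diazo β-keto ester
Product: 21 cyclopropyl β-keto ester (ring C closed; spiro cyclopropane CH2 on the β face of C8; ester α on C14; C12 epimers), via copper carbenoid 20 (not isolated)
Conditions: Cu(acac)2 (10 mol %), toluene, 110 °C, slow addition of 19
Reagents that add atoms: none
Why: Cu(acac)2 is reduced by the diazo compound to the active univalent copper species, which expels dinitrogen from 19 to give the electrophilic carbenoid 20; this adds to the 1,1-disubstituted alkene in one asynchronous [2+1] event in which bonding to the terminal CH2 runs ahead and the bond to C8 follows. The closest known reaction type is the intramolecular cyclopropanation of alkenyl α-diazo β-keto esters to bicyclo[4.1.0]heptan-2-ones under copper catalysis. Ring C closes in the 6-exo mode (C14 to C8, the methylene carbon staying outside the six-membered ring) and the three-membered ring closes in the same event. C8 is controlled by the face of the alkene that is attacked: the β lobe at C8 is 1,3-diaxial to the C10 methyl, while the equatorial tether on C9 reaches the α lobe through a chair-like arrangement, so C14 enters α (equatorial) and the CH2 is pushed into the β-axial position, giving the trans B/C fusion. C14 needs no separate control because a cyclopropane can only be cis-fused to ring C. The step needs addition to the π bond in preference to insertion into the C9–H or C11–H bonds and to dimerisation. Copper carbenoids of the 1,3-dicarbonyl type favour alkenes, the alkene is electron-rich with an unhindered terminus, and slow addition keeps the carbenoid concentration low. Both C12 epimers of 19 can cyclise, since the methyl can sit on either side of the forming ring.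

Step 14
Reactants: 21 cyclopropyl β-keto ester
Product: 22 ring C β-keto ester with the C8 β-methyl group (C12 epimers; C14 keto–enol mixture)
Conditions: Li (2.2 equiv), NH3–THF, −78 °C; NH4Cl
Reagents that add atoms: none
Why: Dissolving-metal cleavage of a doubly activated cyclopropane: the C14–CH2 bond lies outside ring C and overlaps best with the C13 carbonyl π system, so it takes up two electrons, giving the C8 methyl and a β-keto ester enolate that resists further reduction; C8 keeps its configuration.

Step 15
Reactants: 23 methyl (R)-lactate
Product: 24 methyl (R)-2-(tert-butyldimethylsilyloxy)propanoate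
Conditions: TBSCl, imidazole, DMF, rt
Reagents that add atoms: tert-butyldimethylsilyl chloride CC(C)(C)[Si](C)(C)Cl
Why: Standard silylation of a secondary alcohol; the stereocentre is not involved.

Step 16
Reactants: 24 silyl-protected lactate
Product: 26 (R)-allylsilane tert-butyldimethyl{[3-(trimethylsilylmethyl)but-3-en-2-yl]oxy}silane, via bis(trimethylsilylmethyl) carbinol 25 (not isolated)
Conditions: Me3SiCH2MgCl (3 equiv), CeCl3, THF, −78 °C to rt; then silica gel, CH2Cl2
Reagents that add atoms: (trimethylsilyl)methylmagnesium chloride C[Si](C)(C)C[Mg]Cl
Why: Double addition of the non-basic organocerium reagent to the ester, then Peterson elimination of carbinol 25, is the standard route from esters to 2-substituted allylsilanes; the α-stereocentre is not enolised.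

Step 17
Reactants: 26 allylsilane
Product: 27 (R)-allylic bromide [3-(bromomethyl)but-3-en-2-yl]oxy-tert-butyldimethylsilane
Conditions: NBS, CH2Cl2, −78 °C
Reagents that add atoms: N-bromosuccinimide O=C1CCC(=O)N1Br
Why: Electrophilic bromodesilylation: bromine adds to the alkene terminus and the silyl group leaves, giving the transposed but constitutionally identical allylic bromide.

Step 18
Reactants: 22 ring C β-keto ester; 27 (R)-allylic bromide
Product: 29 C12-alkylated β-keto ester (C16 α on C12; C12 methyl β; side-chain C17 R), via dilithium dianion 28 (not isolated)
Conditions: LiN(iPr)2 (2.4 equiv), THF, −78 to 0 °C; add 27, DMPU, −78 to 0 °C; NH4Cl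
Reagents that add atoms: none
Why: γ-Alkylation of a β-keto ester dianion: the second deprotonation at C12 gives 28, whose more basic γ-carbon reacts with the allylic bromide; axial attack through a chair-like transition state is on the α face, away from the C8 and C10 methyls, which sets C12 with C16 α.

Step 19
Reactants: 29 C12-alkylated β-keto ester
Product: 31 side-chain α-silyloxy ketone (C15 ketone), via vicinal diol 30 (not isolated)
Conditions: OsO4 (cat.), NaIO4, 2,6-lutidine, dioxane–H2O, rt
Reagents that add atoms: sodium periodate [Na+].[O-]I(=O)(=O)=O (the oxygen is passed on by osmium tetroxide O=[Os](=O)(=O)=O)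
Why: Lemieux–Johnson cleavage: dihydroxylation of the isolated 1,1-disubstituted alkene to 30 and periodate cleavage unmask the C15 ketone; the hydrogen-bonded, ester-conjugated enol of the β-keto ester is a much poorer osmylation substrate.

Step 20
Reactants: 31 side-chain α-silyloxy ketone
Product: 32 triketo hydroxy ester (C3 ketone and C17 hydroxyl free)
Conditions: 2 M HCl, THF, rt to 40 °C
Reagents that add atoms: water O
Why: Acid hydrolysis removes the secondary silyl ether and the strained dioxolane next to the gem-dimethyl group in one operation; the quaternary C12 blocks furan formation from the 1,4-diketone.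

Step 21
Reactants: 32 triketo hydroxy ester
Product: 34 bridged diketo hydroxy γ-lactone (rings D and E closed; C3 and C13 ketones), via aldol adduct 33 (not isolated)
Conditions: DBU, toluene, rt to 40 °C
Reagents that add atoms: none
Why: Aldol–lactonisation cascade: because C16 is axial α on C12, the C14 enolate can reach the C15 ketone only across the α face, which closes ring D; the reversible aldol is drained by lactonisation of the C17 hydroxyl onto the methyl ester, possible only for the C15 epimer with the hydroxyl endo, so C14 and C15 are set together; DBU is too weak to enolise C17.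

Step 22
Reactants: 34 bridged diketo hydroxy γ-lactone
Product: 35 ring A ε-lactone (O between C3 and C4) with the C13 ketone
Conditions: mCPBA, CH2Cl2, rt
Reagents that add atoms: 3-chloroperbenzoic acid OOC(=O)c1cccc(Cl)c1
Why: Baeyer–Villiger oxidation with migration of the tertiary C4, as for 4,4-dimethyl-3-keto terpenoids; the C13 ketone, flanked by two quaternary bridgeheads, should form its peroxy adduct far more slowly, and no alkene is yet present.

Step 23
Reactants: 35 ε-lactone ketone
Product: 36 1,2-dihydro derivative of the target (C13 exocyclic methylene)
Conditions: Zn, CH2Br2, TiCl4, THF–CH2Cl2, 0 °C to rt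
Reagents that add atoms: dibromomethane BrCBr
Why: Takai–Lombardo methylenation: the non-basic gem-dimetallic titanium reagent converts the non-enolisable bridging ketone into the alkene, does not methylenate lactones, and does not expose the β-hydroxy ketone to base (retro-aldol).

Step 24
Reactants: 36 1,2-dihydro derivative of the target
Product: 39 target, via phenylselenyl lactone 37 (not isolated), via selenoxide 38 (not isolated)
Conditions: LiN(iPr)2 (3 equiv), THF, −78 °C; PhSeBr; AcOH; then 30% H2O2, pyridine, CH2Cl2, 0 °C to rt
Reagents that add atoms: none
Why: α-Selenenylation of the ε-lactone enolate (C2 is the only enolisable carbon once the hydroxyl is deprotonated), oxidation to selenoxide 38 and syn-elimination toward C1 give the cis alkene of ring A; pyridine buffers the selenium acids so that the exocyclic methylene is not epoxidised.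

## Compound list

1 | (R)-Wieland–Miescher ketone | C[C@@]12CCC(=O)C=C1CCCC2=O | starting material
2 | (4aR,5R)-5-hydroxy-4a-methyl-4,4a,5,6,7,8-hexahydronaphthalen-2(3H)-one (9β-hydroxy enone) | C[C@@]12CCC(=O)C=C1CCC[C@H]2O | intermediate
3 | 9β-hydroxy-4-(phenylthiomethyl) enone | C[C@@]12CCC(=O)C(CSc3ccccc3)=C1CCC[C@H]2O | intermediate
4 | lithium 9β-alkoxide of the trans-fused 10-methyl-4-methylenedecalin-3-one | [Li+].[O-][C@H]3[C@]4(C)CCC(=O)C(=C)[C@H]4CCC3 | intermediate (not isolated)
5 | dilithium 9β-alkoxide C3–C4 enolate of the trans-fused 4,10-dimethyldecalin-3-one | [Li+].[Li+].[O-][C@H]3[C@]4(C)CCC([O-])=C(C)[C@H]4CCC3 | intermediate (not isolated)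
6 | trans-fused 9β-hydroxy-4,4,10-trimethyldecalin-3-one (H5 α) | O[C@H]3[C@]4(C)CCC(=O)C(C)(C)[C@H]4CCC3 | intermediate
7 | 3,3-ethylenedioxy-9β-hydroxy-4,4,10-trimethyl-trans-decalin | O[C@H]3[C@]4(C)CCC5(OCCO5)C(C)(C)[C@H]4CCC3 | intermediate
8 | 3,3-ethylenedioxy-4,4,10-trimethyl-trans-decalin-9-one | O=C3[C@]4(C)CCC5(OCCO5)C(C)(C)[C@H]4CCC3 | intermediate
9 | 3,3-ethylenedioxy-4,4,10-trimethyl-9-methylene-trans-decalin | C=C3[C@]4(C)CCC5(OCCO5)C(C)(C)[C@H]4CCC3 | intermediate
10 | 3,3-ethylenedioxy-8-hydroxy-4,4,10-trimethyl-9-methylene-trans-decalin (C8 epimers) | C=C3[C@]4(C)CCC5(OCCO5)C(C)(C)[C@H]4CCC3O | intermediate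
11 | 3,3-ethylenedioxy-4,4,10-trimethyl-9-methylene-trans-decalin-8-one | C=C3[C@]4(C)CCC5(OCCO5)C(C)(C)[C@H]4CCC3=O | intermediate
12 | methyl propionate | CCC(=O)OC | starting material
13 | lithium enolate of methyl propionate | [Li+].CC=C([O-])OC | intermediate (not isolated)
14 | methyl 2-methyl-3-(3,3-ethylenedioxy-4,4,10-trimethyl-8-oxo-trans-decalin-9β-yl)propanoate (H9 α; C12 epimers) | COC(=O)C(C)C[C@H]3[C@]4(C)CCC5(OCCO5)C(C)(C)[C@H]4CCC3=O | intermediate
15 | methyl 2-methyl-3-(3,3-ethylenedioxy-4,4,10-trimethyl-8-methylene-trans-decalin-9β-yl)propanoate (C12 epimers) | COC(=O)C(C)C[C@H]3[C@]4(C)CCC5(OCCO5)C(C)(C)[C@H]4CCC3=C | intermediate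
16 | methyl acetate | CC(=O)OC | starting material
17 | lithium enolate of methyl acetate | [Li+].C=C([O-])OC | intermediate (not isolated)
18 | methyl 4-methyl-3-oxo-5-(3,3-ethylenedioxy-4,4,10-trimethyl-8-methylene-trans-decalin-9β-yl)pentanoate (C12 epimers) | COC(=O)CC(=O)C(C)C[C@H]3[C@]4(C)CCC5(OCCO5)C(C)(C)[C@H]4CCC3=C | intermediate
19 | methyl 2-diazo-4-methyl-3-oxo-5-(3,3-ethylenedioxy-4,4,10-trimethyl-8-methylene-trans-decalin-9β-yl)pentanoate (C12 epimers) | COC(=O)C(=[N+]=[N-])C(=O)C(C)C[C@H]3[C@]4(C)CCC5(OCCO5)C(C)(C)[C@H]4CCC3=C | intermediate
20 | copper carbenoid at C14 of 19 (other ligands on copper not shown) | COC(=O)C(=[Cu])C(=O)C(C)C[C@H]3[C@]4(C)CCC5(OCCO5)C(C)(C)[C@H]4CCC3=C | intermediate (not isolated)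
21 | cyclopropyl β-keto ester: ring C ketone with the C8/C14 cyclopropane (CH2 β on C8; ester α on C14; trans B/C; C12 epimers) | O=C1C(C)C[C@H]3[C@]4(C)CCC5(OCCO5)C(C)(C)[C@H]4CC[C@@]37C[C@@]17C(=O)OC | intermediate
22 | ring C β-keto ester with the C8 β-methyl group (C12 epimers; C14 enolisable) | O=C1C(C)C[C@H]3[C@]4(C)CCC5(OCCO5)C(C)(C)[C@H]4CC[C@]3(C)C1C(=O)OC | intermediate
23 | methyl (R)-lactate | C[C@@H](O)C(=O)OC | starting material
24 | methyl (R)-2-(tert-butyldimethylsilyloxy)propanoate | C[C@@H](O[Si](C)(C)C(C)(C)C)C(=O)OC | intermediate
25 | (R)-3-(tert-butyldimethylsilyloxy)-1-(trimethylsilyl)-2-(trimethylsilylmethyl)butan-2-ol | C[C@@H](O[Si](C)(C)C(C)(C)C)C(O)(C[Si](C)(C)C)C[Si](C)(C)C | intermediate (not isolated)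
26 | (R)-tert-butyldimethyl{[3-(trimethylsilylmethyl)but-3-en-2-yl]oxy}silane | C[C@@H](O[Si](C)(C)C(C)(C)C)C(=C)C[Si](C)(C)C | intermediate
27 | (R)-[3-(bromomethyl)but-3-en-2-yl]oxy-tert-butyldimethylsilane | C[C@@H](O[Si](C)(C)C(C)(C)C)C(=C)CBr | intermediate
28 | dilithium dianion of 22 (C12=C13 enolate and C14=C18 ester enolate) | [Li+].[Li+].[O-]C1=C(C)C[C@H]3[C@]4(C)CCC5(OCCO5)C(C)(C)[C@H]4CC[C@]3(C)C1=C([O-])OC | intermediate (not isolated)
29 | C12-alkylated β-keto ester: 22 carrying on the α face of C12 the (R)-3-(silyloxy)-2-methylenebutyl chain (C14 enolisable) | O=C1[C@](C)(CC(=C)[C@@H](C)O[Si](C)(C)C(C)(C)C)C[C@H]3[C@]4(C)CCC5(OCCO5)C(C)(C)[C@H]4CC[C@]3(C)C1C(=O)OC | intermediate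
30 | vicinal diol from dihydroxylation of the side-chain alkene of 29 (C15 unassigned) | O=C1[C@](C)(CC(O)(CO)[C@@H](C)O[Si](C)(C)C(C)(C)C)C[C@H]3[C@]4(C)CCC5(OCCO5)C(C)(C)[C@H]4CC[C@]3(C)C1C(=O)OC | intermediate (not isolated)
31 | side-chain ketone: C12-[(R)-3-(tert-butyldimethylsilyloxy)-2-oxobutyl] β-keto ester with the ring A dioxolane | O=C1[C@](C)(CC(=O)[C@@H](C)O[Si](C)(C)C(C)(C)C)C[C@H]3[C@]4(C)CCC5(OCCO5)C(C)(C)[C@H]4CC[C@]3(C)C1C(=O)OC | intermediate
32 | triketo hydroxy ester: C12-[(R)-3-hydroxy-2-oxobutyl] β-keto ester with the free C3 ketone | O=C1[C@](C)(CC(=O)[C@@H](C)O)C[C@H]3[C@]4(C)CCC(=O)C(C)(C)[C@H]4CC[C@]3(C)C1C(=O)OC | intermediate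
33 | aldol adduct: ring D closed with the C15 tertiary hydroxyl endo and the methyl ester on C14 (lactone not yet formed) | O=C1[C@@]2(C)C[C@H]3[C@]4(C)CCC(=O)C(C)(C)[C@H]4CC[C@]3(C)[C@]1(C(=O)OC)[C@@](O)([C@@H](C)O)C2 | intermediate (not isolated)
34 | bridged diketo hydroxy γ-lactone (rings B to E of the target; C3 and C13 ketones) | O=C1[C@@]2(C)C[C@H]3[C@]4(C)CCC(=O)C(C)(C)[C@H]4CC[C@]3(C)[C@@]16C(=O)O[C@H](C)[C@@]6(O)C2 | intermediate
35 | saturated ring A ε-lactone with the C13 ketone | O=C1[C@@]2(C)C[C@H]3[C@]4(C)CCC(=O)OC(C)(C)[C@H]4CC[C@]3(C)[C@@]16C(=O)O[C@H](C)[C@@]6(O)C2 | intermediate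
36 | 1,2-dihydro derivative of the target | C=C1[C@@]2(C)C[C@H]3[C@]4(C)CCC(=O)OC(C)(C)[C@H]4CC[C@]3(C)[C@@]13C(=O)O[C@H](C)[C@@]3(O)C2 | intermediate
37 | 2-(phenylselanyl)-1,2-dihydro derivative of the target (C2 epimers) | C=C1[C@@]2(C)C[C@H]3[C@]4(C)CC([Se]c5ccccc5)C(=O)OC(C)(C)[C@H]4CC[C@]3(C)[C@@]16C(=O)O[C@H](C)[C@@]6(O)C2 | intermediate (not isolated)
38 | selenoxide of 37 | C=C1[C@@]2(C)C[C@H]3[C@]4(C)CC([Se](=O)c5ccccc5)C(=O)OC(C)(C)[C@H]4CC[C@]3(C)[C@@]16C(=O)O[C@H](C)[C@@]6(O)C2 | intermediate (not isolated)
39 | target | C=C1[C@@]2(C)C[C@H]3[C@]4(C)C=CC(=O)OC(C)(C)[C@H]4CC[C@]3(C)[C@@]13C(=O)O[C@H](C)[C@@]3(O)C2 | target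

## Step count and least certain steps

Total: 24 steps. Longest linear sequence: 21 steps (steps 1–14 and 18–24); the side chain 27 takes 3 steps (15–17).

**Step 13 (key step).** The most likely failures are insertion of the carbenoid into the C9–H or C11–H bonds, and loss of facial selectivity if the tether reaches the β lobe of the alkene through a boat-like arrangement. Dimerisation of the carbenoid is a lesser risk. Fallback: abandon the diazo route and make the same two bonds in two polar steps from 18. An iodine-promoted carbocyclisation (I2, Ti(OtBu)4, CuO) lets the C14 enol attack the iodonium-activated alkene at C8 and gives the iodomethyl β-keto ester F1. Displacement of iodide by the C14 enolate (K2CO3, 3-exo-tet) then closes the three-membered ring and returns to the route at 21.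

**Step 18.** The dianion may form incompletely at the C12 methine, which would lead to alkylation at C14 or on oxygen. The hindered γ-carbon may also attack the 2-substituted allylic bromide slowly, and facial selectivity at C12 may be incomplete. Fallback: alkylate before the cyclopropane is opened. In 21, C14 is quaternary, so KN(SiMe3)2 can form only the C12 enolate. Reaction with 27 gives the alkylated cyclopropyl ketone F2, and reductive opening of the cyclopropane (Li/NH3 or SmI2) returns to the route at 29. The face of attack in this bicyclic enolate is less predictable than in 28, which is why it is the fallback and not the main route.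

**Step 22.** The peracid may also attack the strained C13 ketone, and the step that follows must then methylenate a hindered ketone beside two lactones. Fallback (it also relieves step 23): keep the dioxolane and invert the order. From 31, nBu4NF removes the silyl group and triggers the aldol–lactonisation to the dioxolane lactone F3 (the same compound as A4). Methylenation of its only ketone (Cp2TiMe2, or Zn/CH2Br2/TiCl4) gives the alkene F4, and aqueous acid gives the C3 ketone F5. A Baeyer–Villiger oxidation with bis(trimethylsilyl) peroxide and SnCl4, an oxidant that leaves alkenes alone, then returns to the route at 36.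

**Step 14.** Excess metal may reduce the ester or the ketone, and some cleavage of the ring-fusion bond C8–C14 would give a ring-expanded product. Fallback: open the ring with a nucleophile instead of electrons. PhSeNa (from PhSeSePh and NaBH4) should attack the unhindered CH2 of the doubly activated cyclopropane of 21 and give the selenide F6. Bu3SnH with AIBN then replaces selenium by hydrogen and returns to the route at 22.

**Step 11.** Proton transfer from C12–H of the α-branched ester to the acetate enolate, and self-condensation of that enolate, may leave 15 unchanged. Fallback: saponify 15 (LiOH) to the acid F7, activate it with carbonyldiimidazole as the acyl imidazolide F8, and acylate Mg(O2CCH2CO2Me)2. Decarboxylation on work-up returns to the route at 18.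

**Step 3.** The one-pot sequence needs four electrons and an elimination in the right order. Protonation of the second enolate before methylation (monomethyl ketone), over-reduction of the C3 carbonyl, or O-methylation at C9 could intervene. Fallback: separate the events. Raney nickel desulfurisation of 3 gives the 4-methyl enone F9, and an ordinary reductive methylation (Li/NH3, then MeI) returns to the route at 6.

## Further compounds

F1 | step 13 | iodomethyl β-keto ester: ring C closed by the C8–C14 bond with CH2I β on C8 (C12 epimers) | O=C1C(C)C[C@H]3[C@]4(C)CCC5(OCCO5)C(C)(C)[C@H]4CC[C@]3(CI)C1C(=O)OC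
F2 | step 18 | C12-alkylated cyclopropyl β-keto ester (21 carrying the side chain of 27 on C12) | O=C1[C@](C)(CC(=C)[C@@H](C)O[Si](C)(C)C(C)(C)C)C[C@H]3[C@]4(C)CCC5(OCCO5)C(C)(C)[C@H]4CC[C@@]37C[C@@]17C(=O)OC
F3 | step 22 | bridged keto hydroxy γ-lactone with the ring A dioxolane | O=C1[C@@]2(C)C[C@H]3[C@]4(C)CCC5(OCCO5)C(C)(C)[C@H]4CC[C@]3(C)[C@@]16C(=O)O[C@H](C)[C@@]6(O)C2
F4 | step 22 | C13-methylene hydroxy γ-lactone with the ring A dioxolane | C=C1[C@@]2(C)C[C@H]3[C@]4(C)CCC5(OCCO5)C(C)(C)[C@H]4CC[C@]3(C)[C@@]16C(=O)O[C@H](C)[C@@]6(O)C2
F5 | step 22 | C13-methylene hydroxy γ-lactone with the free C3 ketone | C=C1[C@@]2(C)C[C@H]3[C@]4(C)CCC(=O)C(C)(C)[C@H]4CC[C@]3(C)[C@@]16C(=O)O[C@H](C)[C@@]6(O)C2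
F6 | step 14 | C8-(phenylselanylmethyl) ring C β-keto ester (C12 epimers) | O=C1C(C)C[C@H]3[C@]4(C)CCC5(OCCO5)C(C)(C)[C@H]4CC[C@]3(C[Se]c6ccccc6)C1C(=O)OC
F7 | step 11 | 2-methyl-3-(3,3-ethylenedioxy-4,4,10-trimethyl-8-methylene-trans-decalin-9β-yl)propanoic acid (C12 epimers) | OC(=O)C(C)C[C@H]3[C@]4(C)CCC5(OCCO5)C(C)(C)[C@H]4CCC3=C
F8 | step 11 | acyl imidazolide of F7 | O=C(n1ccnc1)C(C)C[C@H]3[C@]4(C)CCC5(OCCO5)C(C)(C)[C@H]4CCC3=C
F9 | step 3 | (4aR,5R)-5-hydroxy-1,4a-dimethyl-4,4a,5,6,7,8-hexahydronaphthalen-2(3H)-one (4-methyl enone) | C[C@@]12CCC(=O)C(C)=C1CCC[C@H]2O
A1 | alternative 1 | ring C 2-methyl enone whose C14 ester is the (R)-3-(tert-butyldimethylsilyloxy)but-3-en-2-yl ester | CC=1C(=O)C[C@H]3[C@]4(C)CCC5(OCCO5)C(C)(C)[C@H]4CC[C@]3(C)C=1C(=O)O[C@H](C)C(=C)O[Si](C)(C)C(C)(C)C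
A2 | alternative 1 | cyclobutane-fused γ-lactone photoadduct | C[C@@]12C(=O)C[C@H]3[C@]4(C)CCC5(OCCO5)C(C)(C)[C@H]4CC[C@]3(C)[C@@]16C(=O)O[C@H](C)[C@@]6(O[Si](C)(C)C(C)(C)C)C2
A3 | alternative 2 | ring C β-keto ester with the C12-[(R)-3-hydroxy-2-oxobutyl] chain and the ring A dioxolane | O=C1[C@](C)(CC(=O)[C@@H](C)O)C[C@H]3[C@]4(C)CCC5(OCCO5)C(C)(C)[C@H]4CC[C@]3(C)C1C(=O)OC
A4 | alternative 2 | bicyclo[3.2.1]octan-8-one with fused hydroxy γ-lactone and the ring A dioxolane | O=C1[C@@]2(C)C[C@H]3[C@]4(C)CCC5(OCCO5)C(C)(C)[C@H]4CC[C@]3(C)[C@@]16C(=O)O[C@H](C)[C@@]6(O)C2
A5 | alternative 3 | decalin C9 aldehyde whose C8 carries the 1-(methoxycarbonyl)-2,3-dimethyl-5-oxocyclopent-2-en-1-yl group | O=C[C@H]3[C@]4(C)CCC5(OCCO5)C(C)(C)[C@H]4CC[C@]3(C)[C@]1(C(=O)OC)C(=O)CC(C)=C1C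
A6 | alternative 3 | bicyclo[3.2.1]octanone with the exocyclic methylene bridge and the C11 carbinol | C=C1[C@@]2(C)[C@@H](O)[C@H]3[C@]4(C)CCC5(OCCO5)C(C)(C)[C@H]4CC[C@]3(C)[C@]1(C(=O)OC)C(=O)C2
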